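**Retrosynthetic overview**
- Last operations: acetylation of the C13 hydroxyl and a catalyst-controlled Shi epoxidation of C3=C4 on the macrocyclic diene lactone (the epoxide is the third and last ring).
- C1–C14 bond: intramolecular indium Barbier allylation of an alpha-hydroxy aldehyde by a 2-(bromomethyl)enoate; the 14-membered carbocycle forms first, the cis-fused gamma-lactone second, in the same step.
- Head (C1, C15–C17): allylic chloride + triethyl orthopropiolate (C1–C2 bond), then hydroalumination/hydroxymethylation and bromination.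
- C8 carbinol and 6E-alkene: 7,8-epoxide (ent-Shi) opened and transposed with selenide; C12 and C13: one-flask organocatalytic reduction/alpha-benzoyloxylation relay on an achiral enal (first stereocentres).
- That enal: (2E,6E)-farnesyl acetate (C2–C13 and three methyls) by terminal allylic oxidation and one-carbon Wittig homologation.

Assumption: CNP0202356.4 is exactly the stereoisomer of the given SMILES; in cembrane numbering (C16 lactone carbonyl on C15, lactone O on C14) it is 1S,3R,4R,6E,8S,12S,13R,14R with a cis-fused lactone, and this numbering is used in the explanations.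

**Step 1**
Reactants: 1 (2E,6E)-farnesyl acetate
Product: 3 (2E,6E,10E)-3,7,11-trimethyl-12-oxododeca-2,6,10-trien-1-yl acetate, via allylic alcohol 2 (not isolated)
Conditions: SeO2 (20 mol%), t-BuOOH (70% aq.), salicylic acid (10 mol%), CH2Cl2, rt; filter; then MnO2, CH2Cl2, rt
Reagents that add atoms: tert-butyl hydroperoxide (CC(C)(C)OO)
Why: SeO2/t-BuOOH allylic oxidation (ene reaction, then 2,3-sigmatropic shift) attacks the E-methyl of the most electron-rich terminal alkene of farnesyl acetate, and MnO2 oxidises only the new allylic alcohol; no stereocentre is formed.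

**Step 2**
Reactants: 3 (2E,6E,10E)-3,7,11-trimethyl-12-oxododeca-2,6,10-trien-1-yl acetate
Product: 5 (7E,11E)-13-acetoxy-3,7,11-trimethyltrideca-2,7,11-trienal (2E/2Z mixture), via dienyl methyl ether 4 (not isolated)
Conditions: MeOCH2PPh3Cl, KN(SiMe3)2, THF, −78 to 0 °C; then 1 M HCl, THF, rt
Reagents that add atoms: (methoxymethyl)triphenylphosphonium chloride (COC[P+](c1ccccc1)(c1ccccc1)c1ccccc1.[Cl-]); water (O)
Why: Wittig methoxymethylenation gives a 1-methoxy-1,3-diene whose acid hydrolysis through the vinylogous oxocarbenium ion delivers the one-carbon-homologated, transposed beta,beta-disubstituted enal (C14 aldehyde, C12=C13); the 2E/2Z ratio and any beta,gamma-isomer do not matter because all converge through the same dienamine/iminium in step 3.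

**Step 3**
Reactants: 5 (7E,11E)-13-acetoxy-3,7,11-trimethyltrideca-2,7,11-trienal
Product: 8 (2R,3S,7E,11E)-13-acetoxy-1-hydroxy-3,7,11-trimethyltrideca-7,11-dien-2-yl benzoate, via saturated aldehyde 6 (not isolated), via benzoyloxy aldehyde 7 (not isolated)
Conditions: morpholinium salt of (S)-TRIP [(S)-3,3'-bis(2,4,6-triisopropylphenyl)-1,1'-binaphthyl-2,2'-diyl phosphate] (10 mol%), Hantzsch ester (1.1 equiv), dioxane, 50 °C; then (R)-2-[diphenyl(trimethylsilyloxy)methyl]pyrrolidine (20 mol%), (PhCO2)2, hydroquinone (10 mol%), THF, 0 °C; then NaBH4, MeOH, −20 °C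
Reagents that add atoms: dibenzoyl peroxide (O=C(OOC(=O)c1ccccc1)c1ccccc1)
Why: Proposed new method: a one-flask iminium-to-enamine relay ("reductive alpha-benzoyloxylation") in which counteranion-directed transfer hydrogenation of the E/Z-equilibrating morpholinium iminium sets C12 (S, the sense inferred from citral to citronellal, where the R anion gives the R aldehyde), after which the peroxide scavenges residual morpholine and the E-enamine of the bulky R prolinol silyl ether is benzoyloxylated anti to its CPh2OSiMe3 group to set C13 (R, catalyst control, 12,13-syn), and NaBH4 fixes the labile aldehyde (any benzoate shift to O14 is harmless, step 5 removes it); the closest known reactions are the counteranion-directed enal transfer hydrogenation, the single-amine iminium/enamine hydride–halogen organocascade and the amine-catalysed alpha-benzoyloxylation of aldehydes, which have not been run as one relay with two cycle-specific catalysts on a beta,beta-dialkyl enal.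

**Step 4**
Reactants: 8 (2R,3S,7E,11E)-13-acetoxy-1-hydroxy-3,7,11-trimethyltrideca-7,11-dien-2-yl benzoate
Product: 9 (2R,3S,7S,8S,11E)-13-acetoxy-7,8-epoxy-1-hydroxy-3,7,11-trimethyltridec-11-en-2-yl benzoate
Conditions: ent-Shi ketone (L-fructose-derived, 30 mol%), Oxone (2KHSO5·KHSO4·K2SO4), K2CO3, Bu4NHSO4, MeCN/CH2(OMe)2, aq. Na2B4O7 buffer pH 10.5, −10 to 0 °C
Reagents that add atoms: potassium peroxymonosulfate (KHSO5, [K+].[O-]S(=O)(=O)OO)
Why: Shi asymmetric epoxidation, in which the chiral dioxirane attacks only the electron-rich C7=C8 alkene (C3=C4 is deactivated by its allylic acetate) through the spiro transition state; since the D-fructose ketone gives R,R-epoxides from E-trisubstituted alkenes, its enantiomer gives the 7S,8S-epoxide (cembrane numbering).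

**Step 5**
Reactants: 9 (2R,3S,7S,8S,11E)-13-acetoxy-7,8-epoxy-1-hydroxy-3,7,11-trimethyltridec-11-en-2-yl benzoate
Product: 12 (2R,3S,7S,8E,11E)-3,7,11-trimethyltrideca-8,11-diene-1,2,7,13-tetrol, via epoxy triol 10 (not isolated), via hydroxy selenide 11 (not isolated)
Conditions: K2CO3 (cat.), MeOH, rt; then PhSeSePh, NaBH4, EtOH, reflux; then 30% H2O2, pyridine, THF, 0 °C to rt
Reagents that add atoms: none
Why: Ester methanolysis, then the Sharpless–Lauer epoxide-to-allylic-alcohol transposition, in which PhSe− opens the epoxide by SN2 at the less hindered C7 so the C8–O bond keeps its S configuration, and selenoxide syn-elimination can only use a C6 hydrogen (C8 has none), giving the 6E-alkene and the tertiary allylic alcohol.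

**Step 6**
Reactants: 12 (2R,3S,7S,8E,11E)-3,7,11-trimethyltrideca-8,11-diene-1,2,7,13-tetrol
Product: 13 (2R,3S,7S,8E,11E)-13-chloro-3,7,11-trimethyltrideca-8,11-diene-1,2,7-triol
Conditions: NCS, Me2S, CH2Cl2, −40 to 0 °C
Reagents that add atoms: N-chlorosuccinimide (O=C1CCC(=O)N1Cl)
Why: Corey–Kim chlorination, in which only the alkoxysulfonium salt of the primary allylic alcohol is displaced by chloride (SN2, E geometry kept), while the saturated and the hindered tertiary hydroxyls are returned on work-up.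

**Step 7**
Reactants: 13 (2R,3S,7S,8E,11E)-13-chloro-3,7,11-trimethyltrideca-8,11-diene-1,2,7-triol; 14 3,3,3-triethoxyprop-1-yne
Product: 16 ethyl (5E,8E,10S,14S,15R)-10,15,16-trihydroxy-6,10,14-trimethylhexadeca-5,8-dien-2-ynoate, via orthoester 15 (not isolated)
Conditions: CuI (20 mol%), NaI (cat.), K2CO3, DMF, rt; then 0.1 M citric acid, THF/H2O, rt
Reagents that add atoms: water (O)
Why: Copper acetylide alkylation of the allylic halide (SN2, linear, 3E retained) forms the C1–C2 bond; the orthoester keeps the alkyne from acting as a Michael acceptor toward the free hydroxyls and is hydrolysed to the ethyl ester by acid mild enough for the tertiary allylic alcohol.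

**Step 8**
Reactants: 16 ethyl (5E,8E,10S,14S,15R)-10,15,16-trihydroxy-6,10,14-trimethylhexadeca-5,8-dien-2-ynoate
Product: 18 ethyl (2Z,5E,8E,10S,14S,15R)-10,15,16-trihydroxy-2-(hydroxymethyl)-6,10,14-trimethylhexadeca-2,5,8-trienoate, via vinylalane 17 (not isolated)
Conditions: iBu2AlH (6 equiv), HMPA, THF, 0 °C; then (CH2O)n, 0 °C to rt; aq. KNaC4H4O6 work-up
Reagents that add atoms: formaldehyde as paraformaldehyde (C=O)
Why: Conjugate syn-hydroalumination of the ynoate by the iBu2AlH–HMPA complex (the hydroxyls are first converted into aluminium alkoxides) gives the alpha-alumino acrylate, which adds to formaldehyde with retention (an aluminium variant of the Baylis–Hillman reaction), installing C17.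

**Step 9**
Reactants: 18 ethyl (2Z,5E,8E,10S,14S,15R)-10,15,16-trihydroxy-2-(hydroxymethyl)-6,10,14-trimethylhexadeca-2,5,8-trienoate
Product: 19 ethyl (2E,5E,8E,10S,14S,15R)-2-(bromomethyl)-10,15,16-trihydroxy-6,10,14-trimethylhexadeca-2,5,8-trienoate
Conditions: NBS, Me2S, CH2Cl2, −20 to 0 °C
Reagents that add atoms: N-bromosuccinimide (O=C1CCC(=O)N1Br)
Why: Corey–Kim-type bromination converts only the allylic primary alcohol; the geometry of this allyl bromide is inconsequential because the derived allylindium equilibrates by 1,3-metal shift.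

**Step 10**
Reactants: 19 ethyl (2E,5E,8E,10S,14S,15R)-2-(bromomethyl)-10,15,16-trihydroxy-6,10,14-trimethylhexadeca-2,5,8-trienoate
Product: 22 (1S,3E,6E,8S,12S,13R,14R)-8,13-dihydroxycembra-3,6,15(17)-trien-16,14-olide, via bromo aldehyde 20 (not isolated), via macrocyclic hydroxy ester 21 (not isolated)
Conditions: TEMPO (10 mol%), NCS, Bu4NCl (cat.), CH2Cl2/aq. NaHCO3, 0 °C; then In powder, THF/H2O 1:1, 2 mM, rt; then PPTS (cat.), CH2Cl2, rt
Reagents that add atoms: none
Why: TEMPO/NCS oxidises the primary alcohol selectively to the alpha-hydroxy aldehyde, and the intramolecular indium-mediated aqueous Barbier allylation then closes the 14-membered ring: chelation of indium between the free C13 hydroxyl and the aldehyde gives the 13,14-syn diol (14R), the chair transition state of the gamma-substituted 2-(alkoxycarbonyl)allylindium gives the 1,14-syn adduct (1S), and the C14 hydroxyl lactonises (five-membered ring preferred over the six-membered alternative through O13) to the cis-fused alpha-methylene-gamma-butyrolactone.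

**Step 11**
Reactants: 22 (1S,3E,6E,8S,12S,13R,14R)-8,13-dihydroxycembra-3,6,15(17)-trien-16,14-olide
Product: 23 (1S,3E,6E,8S,12S,13R,14R)-13-acetoxy-8-hydroxycembra-3,6,15(17)-trien-16,14-olide
Conditions: Ac2O, pyridine, DMAP (cat.), CH2Cl2, 0 °C
Reagents that add atoms: acetic anhydride (CC(=O)OC(C)=O)
Why: Acylation of the only secondary hydroxyl; the tertiary allylic C8 hydroxyl is too hindered to react under these conditions.

**Step 12**
Reactants: 23 (1S,3E,6E,8S,12S,13R,14R)-13-acetoxy-8-hydroxycembra-3,6,15(17)-trien-16,14-olide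
Product: 24 (1S,3R,4R,6E,8S,12S,13R,14R)-13-acetoxy-3,4-epoxy-8-hydroxycembra-6,15(17)-dien-16,14-olide
Conditions: Shi ketone (D-fructose-derived, 30 mol%), Oxone (2KHSO5·KHSO4·K2SO4), K2CO3, Bu4NHSO4, MeCN/CH2(OMe)2, aq. Na2B4O7 buffer pH 10.5, −10 °C
Reagents that add atoms: potassium peroxymonosulfate (KHSO5, [K+].[O-]S(=O)(=O)OO)
Why: Shi asymmetric epoxidation, in which the D-fructose-derived dioxirane epoxidises the electron-rich trisubstituted C3=C4 alkene in preference to the hindered, hydroxyl-deactivated disubstituted C6=C7 alkene and the electron-poor methylene lactone, the spiro transition state giving the 3R,4R-epoxide under catalyst control.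

**Compound list**
1 | (2E,6E)-farnesyl acetate, (2E,6E)-3,7,11-trimethyldodeca-2,6,10-trien-1-yl acetate | CC(=O)OC/C=C(\C)CC/C=C(\C)CCC=C(C)C | starting material
2 | (2E,6E,10E)-12-hydroxy-3,7,11-trimethyldodeca-2,6,10-trien-1-yl acetate | CC(=O)OC/C=C(\C)CC/C=C(\C)CC/C=C(\C)CO | intermediate
3 | (2E,6E,10E)-3,7,11-trimethyl-12-oxododeca-2,6,10-trien-1-yl acetate | CC(=O)OC/C=C(\C)CC/C=C(\C)CC/C=C(\C)C=O | intermediate
4 | (2E,6E,10E)-13-methoxy-3,7,11-trimethyltrideca-2,6,10,12-tetraen-1-yl acetate (12E/12Z mixture) | CC(=O)OC/C=C(\C)CC/C=C(\C)CC/C=C(\C)C=COC | intermediate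
5 | (7E,11E)-13-acetoxy-3,7,11-trimethyltrideca-2,7,11-trienal (2E/2Z mixture) | O=CC=C(C)CCC/C(C)=C/CC/C(C)=C/COC(C)=O | intermediate
6 | (3S,7E,11E)-13-acetoxy-3,7,11-trimethyltrideca-7,11-dienal | O=CC[C@@H](C)CCC/C(C)=C/CC/C(C)=C/COC(C)=O | intermediate
7 | (2R,3S,7E,11E)-13-acetoxy-3,7,11-trimethyl-1-oxotrideca-7,11-dien-2-yl benzoate | O=C[C@H](OC(=O)c1ccccc1)[C@@H](C)CCC/C(C)=C/CC/C(C)=C/COC(C)=O | intermediate
8 | (2R,3S,7E,11E)-13-acetoxy-1-hydroxy-3,7,11-trimethyltrideca-7,11-dien-2-yl benzoate | OC[C@H](OC(=O)c1ccccc1)[C@@H](C)CCC/C(C)=C/CC/C(C)=C/COC(C)=O | intermediate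
9 | (2R,3S,7S,8S,11E)-13-acetoxy-7,8-epoxy-1-hydroxy-3,7,11-trimethyltridec-11-en-2-yl benzoate | OC[C@H](OC(=O)c1ccccc1)[C@@H](C)CCC[C@]2(C)O[C@H]2CC/C(C)=C/COC(C)=O | intermediate
10 | (2R,3S,7S,8S,11E)-7,8-epoxy-3,7,11-trimethyltridec-11-ene-1,2,13-triol | OC[C@H](O)[C@@H](C)CCC[C@]1(C)O[C@H]1CC/C(C)=C/CO | intermediate
11 | (2R,3S,7S,8R,11E)-3,7,11-trimethyl-8-(phenylselanyl)tridec-11-ene-1,2,7,13-tetrol | OC[C@H](O)[C@@H](C)CCC[C@](C)(O)[C@H]([Se]c1ccccc1)CC/C(C)=C/CO | intermediate
12 | (2R,3S,7S,8E,11E)-3,7,11-trimethyltrideca-8,11-diene-1,2,7,13-tetrol | OC[C@H](O)[C@@H](C)CCC[C@](C)(O)/C=C/C/C(C)=C/CO | intermediate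
13 | (2R,3S,7S,8E,11E)-13-chloro-3,7,11-trimethyltrideca-8,11-diene-1,2,7-triol | OC[C@H](O)[C@@H](C)CCC[C@](C)(O)/C=C/C/C(C)=C/CCl | intermediate
14 | 3,3,3-triethoxyprop-1-yne (triethyl orthopropiolate) | C#CC(OCC)(OCC)OCC | starting material
15 | (2R,3S,7S,8E,11E)-16,16,16-triethoxy-3,7,11-trimethylhexadeca-8,11-dien-14-yne-1,2,7-triol | OC[C@H](O)[C@@H](C)CCC[C@](C)(O)/C=C/C/C(C)=C/CC#CC(OCC)(OCC)OCC | intermediate
16 | ethyl (5E,8E,10S,14S,15R)-10,15,16-trihydroxy-6,10,14-trimethylhexadeca-5,8-dien-2-ynoate | OC[C@H](O)[C@@H](C)CCC[C@](C)(O)/C=C/C/C(C)=C/CC#CC(=O)OCC | intermediate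
17 | ethyl (2E,5E,8E,10S,14S,15R)-2-(diisobutylalumanyl)-10,15,16-tris[(diisobutylalumanyl)oxy]-6,10,14-trimethylhexadeca-2,5,8-trienoate | CC(C)C[Al](CC(C)C)OC[C@H](O[Al](CC(C)C)CC(C)C)[C@@H](C)CCC[C@](C)(O[Al](CC(C)C)CC(C)C)/C=C/C/C(C)=C/C/C=C(/[Al](CC(C)C)CC(C)C)C(=O)OCC | intermediate
18 | ethyl (2Z,5E,8E,10S,14S,15R)-10,15,16-trihydroxy-2-(hydroxymethyl)-6,10,14-trimethylhexadeca-2,5,8-trienoate | OC[C@H](O)[C@@H](C)CCC[C@](C)(O)/C=C/C/C(C)=C/C/C=C(/CO)C(=O)OCC | intermediate
19 | ethyl (2E,5E,8E,10S,14S,15R)-2-(bromomethyl)-10,15,16-trihydroxy-6,10,14-trimethylhexadeca-2,5,8-trienoate | OC[C@H](O)[C@@H](C)CCC[C@](C)(O)/C=C/C/C(C)=C/C/C=C(/CBr)C(=O)OCC | intermediate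
20 | ethyl (2E,5E,8E,10S,14S,15R)-2-(bromomethyl)-10,15-dihydroxy-6,10,14-trimethyl-16-oxohexadeca-2,5,8-trienoate | O=C[C@H](O)[C@@H](C)CCC[C@](C)(O)/C=C/C/C(C)=C/C/C=C(/CBr)C(=O)OCC | intermediate
21 | ethyl 2-[(1S,2R,3R,4S,8S,9E,12E)-2,3,8-trihydroxy-4,8,12-trimethylcyclotetradeca-9,12-dien-1-yl]prop-2-enoate | CCOC(=O)C(=C)[C@H]1[C@@H](O)[C@H](O)[C@@H](C)CCC[C@](C)(O)/C=C/C/C(C)=C/C1 | intermediate
22 | (1S,3E,6E,8S,12S,13R,14R)-8,13-dihydroxycembra-3,6,15(17)-trien-16,14-olide | C=C1C(=O)O[C@H]2[C@H](O)[C@@H](C)CCC[C@](C)(O)/C=C/C/C(C)=C/C[C@@H]12 | intermediate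
23 | (1S,3E,6E,8S,12S,13R,14R)-13-acetoxy-8-hydroxycembra-3,6,15(17)-trien-16,14-olide | C=C1C(=O)O[C@H]2[C@H](OC(C)=O)[C@@H](C)CCC[C@](C)(O)/C=C/C/C(C)=C/C[C@@H]12 | intermediate
24 | CNP0202356.4, (1S,3R,4R,6E,8S,12S,13R,14R)-13-acetoxy-3,4-epoxy-8-hydroxycembra-6,15(17)-dien-16,14-olide | C=C1C(=O)O[C@H]2[C@H](OC(C)=O)[C@@H](C)CCC[C@](C)(O)/C=C/C[C@@]3(C)O[C@@H]3C[C@@H]12 | target

**Step count and risks**
Total step count: 12. Longest linear sequence: 12 steps (1 to 24); 14 is a commercial reagent.

The three steps most likely to fail: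

Step 3 (the proposed relay). The two catalytic cycles may interfere: residual morpholine enamine could give background benzoyloxylation, the peroxide degrades amines, and the 12,13-selectivity is untested. The fallback uses known chemistry, sets out from 5 and comes back at 12. The counteranion-directed transfer hydrogenation is run alone and aldehyde 6 is isolated. L-Proline-catalysed alpha-aminoxylation with nitrosobenzene (hydrogen-bond-directed, same 13R sense) followed by NaBH4 gives the anilinooxy alcohol F1. Zn/AcOH cleaves the N–O bond to the diol acetate F2. ent-Shi epoxidation gives the epoxy diol acetate F3, which under the conditions of step 5 gives 12.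

Step 8 (hydroalumination/hydroxymethylation on an unprotected triol). Over-reduction of the ester or poor trapping by formaldehyde is possible. The fallback sets out from 13 and comes back at 18. CuI/K2CO3/NaI coupling of 13 with propargyl alcohol gives the skipped enynol F4. Hydroxyl-directed trans-hydroalumination with LiAlH4/AlCl3 followed by I2 gives the 2-iodoallylic alcohol F5. Ethoxycarbonylation with Pd(PPh3)4, CO, EtOH and Et3N then gives 18 with retention of the alkene geometry.

Step 10 (selective oxidation and macro-Barbier closure). The risks are oligomerisation and insufficient 13,14/1,14 control in the ring-forming event. The fallback sets out from 19 and comes back at 22. After the same TEMPO oxidation to 20, stannylation with (Bu3Sn)2 and Pd2(dba)3 gives the allylstannane aldehyde F6, an isolable nucleophile. MgBr2·OEt2 in CH2Cl2 at high dilution then promotes a chelation-controlled intramolecular allylstannane addition (open, syn-selective transition state, a known ring closure for cembranoids) to 21, and PPTS lactonises it to 22.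

Further compounds
F1 | step 3 | (2E,6E,11S,12R)-13-hydroxy-3,7,11-trimethyl-12-[(phenylamino)oxy]trideca-2,6-dien-1-yl acetate | OC[C@H](ONc1ccccc1)[C@@H](C)CCC/C(C)=C/CC/C(C)=C/COC(C)=O
F2 | step 3 | (2E,6E,11S,12R)-12,13-dihydroxy-3,7,11-trimethyltrideca-2,6-dien-1-yl acetate | OC[C@H](O)[C@@H](C)CCC/C(C)=C/CC/C(C)=C/COC(C)=O
F3 | step 3 | (2E,6S,7S,11S,12R)-6,7-epoxy-12,13-dihydroxy-3,7,11-trimethyltridec-2-en-1-yl acetate | OC[C@H](O)[C@@H](C)CCC[C@]1(C)O[C@H]1CC/C(C)=C/COC(C)=O
F4 | step 8 | (5E,8E,10S,14S,15R)-6,10,14-trimethylhexadeca-5,8-dien-2-yne-1,10,15,16-tetrol | OC[C@H](O)[C@@H](C)CCC[C@](C)(O)/C=C/C/C(C)=C/CC#CCO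
F5 | step 8 | (2Z,5E,8E,10S,14S,15R)-2-iodo-6,10,14-trimethylhexadeca-2,5,8-triene-1,10,15,16-tetrol | OC[C@H](O)[C@@H](C)CCC[C@](C)(O)/C=C/C/C(C)=C/C/C=C(/CO)I
F6 | step 10 | ethyl (5E,8E,10S,14S,15R)-10,15-dihydroxy-6,10,14-trimethyl-16-oxo-2-[(tributylstannyl)methyl]hexadeca-2,5,8-trienoate (2E/2Z mixture) | O=C[C@H](O)[C@@H](C)CCC[C@](C)(O)/C=C/C/C(C)=C/CC=C(C[Sn](CCCC)(CCCC)CCCC)C(=O)OCC
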